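Ring A is disconnected with ring C left intact: breaking C4a–C5, C5–C6 and C7–C8 gives a 2-aryl-3-methoxy-4-pyranone and methoxyacetylene. The feature exploited is the substitution pattern of ring A (C5 OH, C6 H, C7 OMe, C8 benzyl, fused at C4a–C8a), which maps exactly onto a ketene carbonyl carbon, the two alkyne carbons and the ketene α-carbon. One operation (photochemical Wolff rearrangement, ketene–alkyne [2+2] addition, 4π opening, 6π electrocyclisation) therefore builds the whole ring with every substituent in place. The precursor is the pyranone bearing at C6 (future C8a) a diazo carbon acylated by a (2-benzyloxyphenyl)acetyl group, with both phenols masked as benzyl ethers.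

Key step: step 10

Remark: the target has no stereocentre; boronic acid 6 and acid 8 are bought as such, and the volatile alkyne 17 is made just before use.

Step 1
Reactants: 1 kojic acid
Product: 2 chlorokojic acid, 2-(chloromethyl)-5-hydroxy-4H-pyran-4-one
Conditions: SOCl2 (neat), rt
Reagents that add atoms: thionyl chloride, O=S(Cl)Cl
Why: Deoxychlorination of the primary alcohol with SOCl2 should be clean because the acidic enolic 5-OH is not converted under these conditions.

Step 2
Reactants: 2 chlorokojic acid
Product: 3 allomaltol, 5-hydroxy-2-methyl-4H-pyran-4-one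
Conditions: Zn dust, conc. HCl, H2O, 70 °C
Reagents that add atoms: none
Why: Dissolving-metal reductive dechlorination of the activated (pyranonyl)methyl chloride should leave the pyranone ring untouched.

Step 3
Reactants: 3 allomaltol
Product: 4 2-bromo-3-hydroxy-6-methyl-4H-pyran-4-one
Conditions: NBS, MeCN, 0 °C to rt, dark
Reagents that add atoms: N-bromosuccinimide, O=C1CCC(=O)N1Br
Why: Electrophilic bromination of the enol should occur only at the ring carbon between O1 and the hydroxylated carbon, the nucleophilic enol terminus, as in the bromination of kojic acid; brominating before O-methylation keeps this site selectivity.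

Step 4
Reactants: 4 2-bromo-3-hydroxy-6-methyl-4H-pyran-4-one
Product: 5 2-bromo-3-methoxy-6-methyl-4H-pyran-4-one
Conditions: MeI, K2CO3, DMF, rt
Reagents that add atoms: iodomethane, CI
Why: Williamson O-methylation of the acidic enolic hydroxyl should proceed with a mild carbonate base that does not displace the vinylogous acyl bromide.

Step 5
Reactants: 5 2-bromo-3-methoxy-6-methyl-4H-pyran-4-one; 6 (4-benzyloxy-3-methoxyphenyl)boronic acid
Product: 7 2-(4-benzyloxy-3-methoxyphenyl)-3-methoxy-6-methyl-4H-pyran-4-one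
Conditions: Pd(PPh3)4 (5 mol %), K2CO3, toluene/EtOH/H2O, 80 °C
Reagents that add atoms: none
Why: Suzuki–Miyaura coupling should be easy because the C–Br bond of a 2-bromo-4-pyranone is a vinylogous acyl bromide and undergoes oxidative addition readily, while the methyl and benzyl ethers are inert.

Step 6
Reactants: 8 (2-benzyloxyphenyl)acetic acid
Product: 10 2-(2-benzyloxyphenyl)-N-methoxy-N-methylacetamide, via acyl imidazole 9 (not isolated)
Conditions: CDI, CH2Cl2, rt; then MeNHOMe·HCl, rt
Reagents that add atoms: N,O-dimethylhydroxylamine hydrochloride, CNOC.Cl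
Why: Carbonyldiimidazole activation followed by aminolysis of the acyl imidazole is a standard Weinreb amide synthesis and needs no strong base that could enolise the arylacetyl unit.

Step 7
Reactants: 7 2-(4-benzyloxy-3-methoxyphenyl)-3-methoxy-6-methyl-4H-pyran-4-one; 10 2-(2-benzyloxyphenyl)-N-methoxy-N-methylacetamide
Product: 13 2-(4-benzyloxy-3-methoxyphenyl)-6-[3-(2-benzyloxyphenyl)-2-oxopropyl]-3-methoxy-4H-pyran-4-one, via lithium dienolate 11 (not isolated), via tetrahedral lithium adduct 12 (not isolated)
Conditions: LiN(SiMe3)2 (1.2 equiv), THF, −78 °C; then 10 (1.3 equiv), −78 to −20 °C; AcOH quench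
Reagents that add atoms: none
Why: Lateral deprotonation of the 6-methyl group (the γ-position of the vinylogous ester) gives a dienolate that should be C-acylated at the exocyclic carbon in a Claisen-type acylation; the Weinreb amide is less acidic than an arylacetate ester and holds the adduct until the quench, so the acidic ketone is never exposed to base.

Step 8
Reactants: 13 2-(4-benzyloxy-3-methoxyphenyl)-6-[3-(2-benzyloxyphenyl)-2-oxopropyl]-3-methoxy-4H-pyran-4-one
Product: 14 2-(4-benzyloxy-3-methoxyphenyl)-6-[3-(2-benzyloxyphenyl)-1-diazo-2-oxopropyl]-3-methoxy-4H-pyran-4-one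
Conditions: p-ABSA (1.1 equiv), Et3N, MeCN, 0 °C to rt; used at once, kept cold and dark
Reagents that add atoms: 4-acetamidobenzenesulfonyl azide, CC(=O)Nc1ccc(cc1)S(=O)(=O)N=[N+]=[N-]
Why: Regitz diazo transfer should select the methylene between the ketone and the pyranone, a vinylogous 1,3-dicarbonyl position that an amine base deprotonates, over the far less acidic benzylic methylene on the other side of the ketone.

Step 9
Reactants: 15 chloroacetaldehyde dimethyl acetal
Product: 17 methoxyacetylene, via sodium methoxyacetylide 16 (not isolated)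
Conditions: NaNH2 (3 equiv), liq. NH3, −33 °C; NH3 evaporated; then cold brine, −70 °C; distilled into a cold trap
Reagents that add atoms: none
Why: Twofold base-induced elimination (loss of methanol, then of HCl) with a third equivalent of amide gives the acetylide, and protonation releases the alkyne, a known preparation of alkoxyacetylenes.

Step 10
Reactants: 14 2-(4-benzyloxy-3-methoxyphenyl)-6-[3-(2-benzyloxyphenyl)-1-diazo-2-oxopropyl]-3-methoxy-4H-pyran-4-one; 17 methoxyacetylene
Product: 22 8-(2-benzyloxybenzyl)-2-(4-benzyloxy-3-methoxyphenyl)-5-hydroxy-3,7-dimethoxychromen-4-one, via ketene 18 (not isolated), via cyclobutenone 19 (not isolated), via dienylketene 20 (not isolated), via 4aH-dienone 21 (not isolated)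
Conditions: 17 (5 equiv), hν (440 nm LEDs), ClCH2CH2Cl, 0 °C, sealed tube; then 80 °C, dark
Reagents that add atoms: none
Why: Proposed new method: irradiation should expel N2 from 14 with migration of the (2-benzyloxyphenyl)methyl group to the former diazo carbon (Wolff rearrangement) to give ketene 18, whose carbonyl carbon bonds to the CH terminus of the ynol ether and whose α-carbon bonds to the methoxy-bearing carbon ([2+2] cycloaddition) to give cyclobutenone 19, and on heating 19 should open (4π) to dienylketene 20, which closes (6π) onto the pyranone C5–H carbon and tautomerises through dienone 21 to phenol 22. The closest known reaction type is the Danheiser benzannulation of aryl and heteroaryl α-diazo ketones with alkoxy- and siloxyalkynes; new here is a 4-pyranone C5=C6 bond as the terminal 2π unit, which should close more readily than a benzene ring because less aromatic stabilisation is given up. Ring A is the only ring closed, by a thermal disrotatory 6π electrocyclisation that forms C4a–C5 after C5–C6 and C7–C8 have been made in the [2+2] step, and no stereocentre survives because the quaternary carbon of 19 and C4a of 21 are transient. The regiochemistry needed (alkyne CH to the ketene carbonyl carbon, hence C6 H and C7 OMe) is secured by the polarisation of the ynol ether, and the closure has one site only because C5 is the single free position next to the ketene-bearing carbon. The 4π opening must turn the pyranonyl group inward, which its acceptor character favours, and the other isomer can only revert to 19. A 1,2-hydrogen shift of the carbene is excluded because the diazo carbon has no neighbouring C–H, both phenols are benzylated so that no OH intercepts the ketenes, and 440 nm light should be absorbed by the conjugated diazo chromophore but not by the pyranone (365 nm is the alternative if absorption proves too weak).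

Step 11
Reactants: 22 8-(2-benzyloxybenzyl)-2-(4-benzyloxy-3-methoxyphenyl)-5-hydroxy-3,7-dimethoxychromen-4-one
Product: 23 8-(2-hydroxybenzyl)-5-hydroxy-2-(4-hydroxy-3-methoxyphenyl)-3,7-dimethoxychromen-4-one (target, CNP0281421.0)
Conditions: H2 (1 atm), 10% Pd/C, EtOAc/MeOH, rt
Reagents that add atoms: none
Why: Catalytic hydrogenolysis should cleave both aryl benzyl ethers, while the diarylmethane C–C bond and the tetrasubstituted C2=C3 bond of the chromone are not expected to react under these mild conditions.

Compound list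
1 | kojic acid, 5-hydroxy-2-(hydroxymethyl)-4H-pyran-4-one | O=c1cc(CO)occ1O | starting material
2 | chlorokojic acid, 2-(chloromethyl)-5-hydroxy-4H-pyran-4-one | O=c1cc(CCl)occ1O | intermediate
3 | allomaltol, 5-hydroxy-2-methyl-4H-pyran-4-one | Cc1cc(=O)c(O)co1 | intermediate
4 | 2-bromo-3-hydroxy-6-methyl-4H-pyran-4-one | Cc1cc(=O)c(O)c(Br)o1 | intermediate
5 | 2-bromo-3-methoxy-6-methyl-4H-pyran-4-one | COc1c(Br)oc(C)cc1=O | intermediate
6 | (4-benzyloxy-3-methoxyphenyl)boronic acid | COc1cc(B(O)O)ccc1OCc1ccccc1 | starting material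
7 | 2-(4-benzyloxy-3-methoxyphenyl)-3-methoxy-6-methyl-4H-pyran-4-one | COc1cc(-c2oc(C)cc(=O)c2OC)ccc1OCc1ccccc1 | intermediate
8 | (2-benzyloxyphenyl)acetic acid | OC(=O)Cc1ccccc1OCc1ccccc1 | starting material
9 | 1-[(2-benzyloxyphenyl)acetyl]imidazole (formed in the flask, not isolated) | O=C(Cc1ccccc1OCc1ccccc1)n1ccnc1 | intermediate
10 | 2-(2-benzyloxyphenyl)-N-methoxy-N-methylacetamide | CON(C)C(=O)Cc1ccccc1OCc1ccccc1 | intermediate
11 | lithium 6-(4-benzyloxy-3-methoxyphenyl)-5-methoxy-2-methylidene-2H-pyran-4-olate (formed in the flask, not isolated) | [Li+].C=C1C=C([O-])C(OC)=C(c2ccc(OCc3ccccc3)c(OC)c2)O1 | intermediate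
12 | lithium 1-[6-(4-benzyloxy-3-methoxyphenyl)-5-methoxy-4-oxo-4H-pyran-2-yl]-3-(2-benzyloxyphenyl)-2-[methoxy(methyl)amino]propan-2-olate (formed in the flask, not isolated) | [Li+].COc1cc(-c2oc(CC([O-])(Cc3ccccc3OCc3ccccc3)N(C)OC)cc(=O)c2OC)ccc1OCc1ccccc1 | intermediate
13 | 2-(4-benzyloxy-3-methoxyphenyl)-6-[3-(2-benzyloxyphenyl)-2-oxopropyl]-3-methoxy-4H-pyran-4-one | COc1cc(-c2oc(CC(=O)Cc3ccccc3OCc3ccccc3)cc(=O)c2OC)ccc1OCc1ccccc1 | intermediate
14 | 2-(4-benzyloxy-3-methoxyphenyl)-6-[3-(2-benzyloxyphenyl)-1-diazo-2-oxopropyl]-3-methoxy-4H-pyran-4-one | COc1cc(-c2oc(C(=[N+]=[N-])C(=O)Cc3ccccc3OCc3ccccc3)cc(=O)c2OC)ccc1OCc1ccccc1 | intermediate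
15 | chloroacetaldehyde dimethyl acetal, 2-chloro-1,1-dimethoxyethane | COC(CCl)OC | starting material
16 | sodium methoxyacetylide (formed in the flask, not isolated) | [Na+].[C-]#COC | intermediate
17 | methoxyacetylene | C#COC | intermediate
18 | 2-[6-(4-benzyloxy-3-methoxyphenyl)-5-methoxy-4-oxo-4H-pyran-2-yl]-3-(2-benzyloxyphenyl)prop-1-en-1-one, the ketene (formed in the flask, not isolated) | COc1cc(-c2oc(C(=C=O)Cc3ccccc3OCc3ccccc3)cc(=O)c2OC)ccc1OCc1ccccc1 | intermediate
19 | 4-(2-benzyloxybenzyl)-4-[6-(4-benzyloxy-3-methoxyphenyl)-5-methoxy-4-oxo-4H-pyran-2-yl]-3-methoxycyclobut-2-en-1-one, racemic (formed in the flask, not isolated) | COC1=CC(=O)C1(Cc1ccccc1OCc1ccccc1)c1cc(=O)c(OC)c(-c2ccc(OCc3ccccc3)c(OC)c2)o1 | intermediate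
20 | (3E)-5-(2-benzyloxyphenyl)-4-[6-(4-benzyloxy-3-methoxyphenyl)-5-methoxy-4-oxo-4H-pyran-2-yl]-3-methoxypenta-1,3-dien-1-one, ketenyl group cis to the pyranonyl group (formed in the flask, not isolated) | O=C=C/C(OC)=C(/Cc1ccccc1OCc1ccccc1)c1cc(=O)c(OC)c(-c2ccc(OCc3ccccc3)c(OC)c2)o1 | intermediate
21 | 8-(2-benzyloxybenzyl)-2-(4-benzyloxy-3-methoxyphenyl)-3,7-dimethoxy-4aH-chromene-4,5-dione, racemic at C4a (formed in the flask, not isolated) | COC1=CC(=O)C2C(=O)C(OC)=C(c3ccc(OCc4ccccc4)c(OC)c3)OC2=C1Cc1ccccc1OCc1ccccc1 | intermediate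
22 | 8-(2-benzyloxybenzyl)-2-(4-benzyloxy-3-methoxyphenyl)-5-hydroxy-3,7-dimethoxychromen-4-one | COc1cc(-c2oc3c(Cc4ccccc4OCc4ccccc4)c(OC)cc(O)c3c(=O)c2OC)ccc1OCc1ccccc1 | intermediate
23 | 8-(2-hydroxybenzyl)-5-hydroxy-2-(4-hydroxy-3-methoxyphenyl)-3,7-dimethoxychromen-4-one | COc1cc(-c2oc3c(Cc4ccccc4O)c(OC)cc(O)c3c(=O)c2OC)ccc1O | target

Total step count: 11. Longest linear sequence: 9 steps (1, 2, 3, 4, 5, 7, 8, 10, 11).

Steps most likely to fail

Step 10. The dienylketene may not close onto the pyranone C5–H carbon: it may revert or oligomerise, or the photochemically formed carbene may be diverted (for example by ylide formation at the ortho benzyloxy oxygen) before the Wolff shift. The fallback takes ring A from an aromatic starting material and builds ring C last by known flavonoid chemistry. It sets out from acid 8, which still supplies the benzyl group, and comes back to the route at target 23.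
- 3,5-Dimethoxyphenol is acylated with methoxyacetyl chloride (BF3·OEt2, Fries conditions) to 1-(2-hydroxy-4,6-dimethoxyphenyl)-2-methoxyethanone F1.
- Iodination ortho to the chelated phenol (N-iodosuccinimide, cat. CF3CO2H, MeCN) should give 1-(2-hydroxy-3-iodo-4,6-dimethoxyphenyl)-2-methoxyethanone F2.
- Claisen–Schmidt condensation with commercial 4-benzyloxy-3-methoxybenzaldehyde (KOH, EtOH) should give (Z)-3-(4-benzyloxy-3-methoxyphenyl)-1-(2-hydroxy-3-iodo-4,6-dimethoxyphenyl)-2-methoxyprop-2-en-1-one F3.
- Oxidative cyclisation (cat. I2, DMSO, 110 °C) should give 2-(4-benzyloxy-3-methoxyphenyl)-8-iodo-3,5,7-trimethoxychromen-4-one F4.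
- Decarboxylative arylation of 8 with F4 under dual nickel/iridium photoredox catalysis (NiCl2(MeOCH2CH2OMe), 4,4'-di-tert-butyl-2,2'-bipyridine, Ir[dF(CF3)ppy]2(dtbbpy)PF6, Cs2CO3, DMF, blue LEDs) should give 8-(2-benzyloxybenzyl)-2-(4-benzyloxy-3-methoxyphenyl)-3,5,7-trimethoxychromen-4-one F5.
- BCl3 (CH2Cl2, −78 to 0 °C) should then cleave both benzyl ethers and, through chelation to the C4 carbonyl, the C5 methyl ether, giving 23.

Step 8. Diazo transfer may lose site selectivity and also attack the benzylic methylene, or the vinylogous diazo ketone may cyclise onto the pyranone double bond to a pyrazole before it is used. The fallback generates the same ketene without any diazo compound, by dehydrochlorination of an acid chloride. It sets out from pyranone 7 and comes back to the route at ketene 18 inside step 10.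
- Lateral alkylation of 7 (LiN(SiMe3)2, THF, −78 °C; 2-(benzyloxy)benzyl bromide) should give 2-(4-benzyloxy-3-methoxyphenyl)-6-[2-(2-benzyloxyphenyl)ethyl]-3-methoxy-4H-pyran-4-one F6.
- A second lateral deprotonation and carboxylation (LiN(SiMe3)2; CO2; cold acidic work-up) should give racemic 2-[6-(4-benzyloxy-3-methoxyphenyl)-5-methoxy-4-oxo-4H-pyran-2-yl]-3-(2-benzyloxyphenyl)propanoic acid F7.
- Oxalyl chloride (cat. DMF, CH2Cl2, 0 °C) should give 2-[6-(4-benzyloxy-3-methoxyphenyl)-5-methoxy-4-oxo-4H-pyran-2-yl]-3-(2-benzyloxyphenyl)propanoyl chloride F8.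
- Et3N in the presence of 17 should release ketene 18, which is carried on as in step 10.

Step 7. Proton transfer from the enolisable Weinreb amide to the dienolate may outrun C–C bond formation and return 7. The fallback reverses the polarity, so that the pyranone side becomes the acyl electrophile and no enolisable electrophile is needed. It sets out from pyranone 7 and comes back to the route at ketone 13.
- Dienolate 11 (from 7 with 2.2 equiv LiN(SiMe3)2) is acylated with S-ethyl chlorothioformate to S-ethyl 2-[6-(4-benzyloxy-3-methoxyphenyl)-5-methoxy-4-oxo-4H-pyran-2-yl]ethanethioate F9.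
- Fukuyama coupling (PdCl2(PPh3)2, THF/toluene, rt) with (2-benzyloxybenzyl)zinc bromide F10, made from 2-(benzyloxy)benzyl bromide and zinc dust, should give 13.

Further compounds
F1 | step 10 | 1-(2-hydroxy-4,6-dimethoxyphenyl)-2-methoxyethanone | COCC(=O)c1c(O)cc(OC)cc1OC
F2 | step 10 | 1-(2-hydroxy-3-iodo-4,6-dimethoxyphenyl)-2-methoxyethanone | COCC(=O)c1c(OC)cc(OC)c(I)c1O
F3 | step 10 | (Z)-3-(4-benzyloxy-3-methoxyphenyl)-1-(2-hydroxy-3-iodo-4,6-dimethoxyphenyl)-2-methoxyprop-2-en-1-one | CO/C(=C\c1ccc(OCc2ccccc2)c(OC)c1)C(=O)c1c(OC)cc(OC)c(I)c1O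
F4 | step 10 | 2-(4-benzyloxy-3-methoxyphenyl)-8-iodo-3,5,7-trimethoxychromen-4-one | COc1cc(-c2oc3c(I)c(OC)cc(OC)c3c(=O)c2OC)ccc1OCc1ccccc1
F5 | step 10 | 8-(2-benzyloxybenzyl)-2-(4-benzyloxy-3-methoxyphenyl)-3,5,7-trimethoxychromen-4-one | COc1cc(-c2oc3c(Cc4ccccc4OCc4ccccc4)c(OC)cc(OC)c3c(=O)c2OC)ccc1OCc1ccccc1
F6 | step 8 | 2-(4-benzyloxy-3-methoxyphenyl)-6-[2-(2-benzyloxyphenyl)ethyl]-3-methoxy-4H-pyran-4-one | COc1cc(-c2oc(CCc3ccccc3OCc3ccccc3)cc(=O)c2OC)ccc1OCc1ccccc1
F7 | step 8 | 2-[6-(4-benzyloxy-3-methoxyphenyl)-5-methoxy-4-oxo-4H-pyran-2-yl]-3-(2-benzyloxyphenyl)propanoic acid (racemic) | COc1cc(-c2oc(C(Cc3ccccc3OCc3ccccc3)C(=O)O)cc(=O)c2OC)ccc1OCc1ccccc1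
F8 | step 8 | 2-[6-(4-benzyloxy-3-methoxyphenyl)-5-methoxy-4-oxo-4H-pyran-2-yl]-3-(2-benzyloxyphenyl)propanoyl chloride (racemic) | COc1cc(-c2oc(C(Cc3ccccc3OCc3ccccc3)C(Cl)=O)cc(=O)c2OC)ccc1OCc1ccccc1
F9 | step 7 | S-ethyl 2-[6-(4-benzyloxy-3-methoxyphenyl)-5-methoxy-4-oxo-4H-pyran-2-yl]ethanethioate | CCSC(=O)Cc1cc(=O)c(OC)c(-c2ccc(OCc3ccccc3)c(OC)c2)o1
F10 | step 7 | (2-benzyloxybenzyl)zinc bromide | Br[Zn]Cc1ccccc1OCc1ccccc1
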